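**Strategy**

Ring C of the 7-methoxyflavanone unit is read as an aryl aldehyde C=O (C2 and O1) inserted between C3, the α-carbon of the C4 ketone, and C8a of ring A, which lies ortho to that ketone and can therefore carry a fluoride leaving group. One operation does this: a catalyst-controlled Mukaiyama aldol of a 2-fluoroacetophenone enol silane with the aldehyde forms C2–C3 and sets C2 (S), and fluoride then releases the aldolate oxygen, which closes O1–C8a by intramolecular SNAr. The precursor pair is a diaryl ether benzaldehyde, its second formyl group masked as a dioxolane, and the enol silane; the same annulation later builds the second flavanone.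

Key step: step 8

Remark on the chemistry: the B-butyl oxazaborolidinone made from N-tosyl-(R)-tryptophan is taken to deliver the enol silane to the si face of an aryl aldehyde (S carbinol), its enantiomer giving the R aldol. This sense is assigned from the usual model for this catalyst and should be confirmed on the first run; if it proves opposite, the (S)-tryptophan catalyst is used in steps 8 and 10 with no other change.

**Route**

Step 1
Reactants: 1 5-fluorobenzene-1,3-diol
Product: 2 1-(2-fluoro-4,6-dihydroxyphenyl)ethan-1-one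
Conditions: MeCN, ZnCl2, HCl (g), Et2O, 0 °C; then H2O, reflux
Reagents that add atoms: acetonitrile (CC#N); water (O)
Why: Houben–Hoesch acylation, in which the nitrilium electrophile should attack C4 (para to one hydroxyl, ortho to the other) rather than the doubly flanked C2, and the ketiminium chloride is hydrolysed to the methyl ketone.

Step 2
Reactants: 2 1-(2-fluoro-4,6-dihydroxyphenyl)ethan-1-one
Product: 3 1-(2-fluoro-6-hydroxy-4-methoxyphenyl)ethan-1-one
Conditions: MeI (1.05 equiv), K2CO3 (1.1 equiv), acetone, 40 °C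
Reagents that add atoms: iodomethane (CI)
Why: Williamson etherification, selective because the 4-hydroxyl is the more acidic, unchelated phenol while the 6-hydroxyl is held in a hydrogen bond to the acetyl oxygen.

Step 3
Reactants: 3 1-(2-fluoro-6-hydroxy-4-methoxyphenyl)ethan-1-one
Product: 4 1-[2-(benzyloxy)-6-fluoro-4-methoxyphenyl]ethan-1-one
Conditions: BnBr, K2CO3, DMF, 60 °C
Reagents that add atoms: benzyl bromide (BrCc1ccccc1)
Why: Williamson etherification, where DMF and mild heating overcome the hydrogen bond of the remaining phenol and the aryl fluoride is inert to carbonate.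

Step 4
Reactants: 4 1-[2-(benzyloxy)-6-fluoro-4-methoxyphenyl]ethan-1-one
Product: 5 {[1-(2-(benzyloxy)-6-fluoro-4-methoxyphenyl)ethenyl]oxy}trimethylsilane
Conditions: LiN(SiMe3)2, THF, –78 °C; TMSCl, –78 → 0 °C; non-aqueous work-up
Reagents that add atoms: chlorotrimethylsilane (C[Si](C)(C)Cl)
Why: Silyl enol ether formation by kinetic deprotonation of the only enolisable position and O-silylation of the lithium enolate, the hindered amide base being unreactive toward the aryl fluoride at this temperature.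

Step 5
Reactants: 2 1-(2-fluoro-4,6-dihydroxyphenyl)ethan-1-one
Product: 6 1-[2,4-bis(benzyloxy)-6-fluorophenyl]ethan-1-one
Conditions: BnBr (2.4 equiv), K2CO3, DMF, 60 °C
Reagents that add atoms: benzyl bromide (BrCc1ccccc1)
Why: Twofold Williamson etherification, the free 4-hydroxyl reacting first and the chelated 6-hydroxyl following in warm DMF.

Step 6
Reactants: 6 1-[2,4-bis(benzyloxy)-6-fluorophenyl]ethan-1-one
Product: 7 {[1-(2,4-bis(benzyloxy)-6-fluorophenyl)ethenyl]oxy}trimethylsilane
Conditions: LiN(SiMe3)2, THF, –78 °C; TMSCl, –78 → 0 °C; non-aqueous work-up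
Reagents that add atoms: chlorotrimethylsilane (C[Si](C)(C)Cl)
Why: Silyl enol ether formation from the lithium enolate of the methyl ketone, as in step 4.

Step 7
Reactants: 8 4-(benzyloxy)-3-hydroxybenzaldehyde; 9 2-(4-bromophenyl)-1,3-dioxolane
Product: 10 4-(benzyloxy)-3-[4-(1,3-dioxolan-2-yl)phenoxy]benzaldehyde
Conditions: CuI (10 mol %), N,N-dimethylglycine hydrochloride (30 mol %), Cs2CO3, 1,4-dioxane, 90 °C
Reagents that add atoms: none
Why: Ullmann diaryl ether coupling catalysed by monovalent copper with an amino acid ligand, which tolerates the formyl group, the benzyl ether and the acetal and leaves the two formyl carbons of the future diaryl ether differentiated.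

Step 8
Reactants: 10 4-(benzyloxy)-3-[4-(1,3-dioxolan-2-yl)phenoxy]benzaldehyde; 5 {[1-(2-(benzyloxy)-6-fluoro-4-methoxyphenyl)ethenyl]oxy}trimethylsilane
Product: 12 (2S)-5-(benzyloxy)-2-{4-(benzyloxy)-3-[4-(1,3-dioxolan-2-yl)phenoxy]phenyl}-7-methoxychroman-4-one, via trimethylsilyl aldol ether 11 (not isolated)
Conditions: 5 (1.1 equiv), B-butyl oxazaborolidinone from N-tosyl-(R)-tryptophan and BuB(OH)2 (20 mol %), EtCN, –78 °C; then Bu4NF (0.2 equiv, THF), –78 → 23 °C
Reagents that add atoms: none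
Why: The boron Lewis acid binds the formyl group of 10 and enol silane 5 adds through an open transition state to give silyl ether 11 (C2–C3 bond); fluoride then unmasks the alkoxide, which adds to C8a ortho to the ketone and expels fluoride through an anionic σ-adduct (O1–C8a bond), the released fluoride carrying the chain so that the net by-product is Me3SiF. The closest known reactions are the oxazaborolidinone-catalysed Mukaiyama aldol of acetophenone enol silanes with aryl aldehydes and the fluoride-promoted SNAr etherification of silyl ethers with ortho-acyl fluoroarenes. The one ring closed is the six-membered pyranone ring C, by intramolecular addition–elimination at an arene carbon (6-exo-trig when counted on the C8a–C8 π bond). The only new stereocentre, C2, is fixed by the catalyst in the aldol stage (one aldehyde face shielded by the indole, si-face attack, S) and is not touched in the ring closure because the C2–O bond stays intact. The step needs ring closure to outrun retro-aldol cleavage and E1cB dehydration of the aldolate, and needs the aldehyde to react in preference to the dioxolane; the ketone-activated ortho C–F bond, the six-ring geometry, the low alkoxide concentration under catalytic fluoride and the weak Lewis acid at –78 °C are relied on for this.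

Step 9
Reactants: 12 (2S)-5-(benzyloxy)-2-{4-(benzyloxy)-3-[4-(1,3-dioxolan-2-yl)phenoxy]phenyl}-7-methoxychroman-4-one
Product: 13 4-{2-(benzyloxy)-5-[(2S)-5-(benzyloxy)-7-methoxy-4-oxochroman-2-yl]phenoxy}benzaldehyde
Conditions: 1 M HCl, THF, 23 °C
Reagents that add atoms: water (O)
Why: Acid-catalysed acetal hydrolysis of the aryl dioxolane, dilute acid at room temperature leaving the benzyl ethers and the flavanone with its C2 stereocentre untouched.

Step 10
Reactants: 13 4-{2-(benzyloxy)-5-[(2S)-5-(benzyloxy)-7-methoxy-4-oxochroman-2-yl]phenoxy}benzaldehyde; 7 {[1-(2,4-bis(benzyloxy)-6-fluorophenyl)ethenyl]oxy}trimethylsilane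
Product: 15 (2S)-5,7-bis(benzyloxy)-2-(4-{2-(benzyloxy)-5-[(2S)-5-(benzyloxy)-7-methoxy-4-oxochroman-2-yl]phenoxy}phenyl)chroman-4-one, via trimethylsilyl aldol ether 14 (not isolated)
Conditions: 7 (1.1 equiv), B-butyl oxazaborolidinone from N-tosyl-(R)-tryptophan and BuB(OH)2 (20 mol %), EtCN, –78 °C; then Bu4NF (0.2 equiv, THF), –78 → 23 °C
Reagents that add atoms: none
Why: The same Mukaiyama aldol and fluoride-triggered SNAr sequence as in step 8, the catalyst again adding the enol silane to the si face so that the second C2 should be S irrespective of the remote first stereocentre, with only catalytic fluoride to spare the flavanone already present.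

Step 11
Reactants: 15 (2S)-5,7-bis(benzyloxy)-2-(4-{2-(benzyloxy)-5-[(2S)-5-(benzyloxy)-7-methoxy-4-oxochroman-2-yl]phenoxy}phenyl)chroman-4-one
Product: 16 7-O-methyltetrahydroochnaflavone
Conditions: H2 (1 atm), Pd/C (10 % Pd), EtOAc–MeOH, 23 °C
Reagents that add atoms: none
Why: Hydrogenolysis of the four benzyl aryl ethers, which under one atmosphere at room temperature is expected to spare the cyclic benzylic C2–O1 bonds, the ketones, the methyl ether and both stereocentres.

**Compound list**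

1 | 5-fluorobenzene-1,3-diol (5-fluororesorcinol) | Oc1cc(O)cc(F)c1 | starting material
2 | 1-(2-fluoro-4,6-dihydroxyphenyl)ethan-1-one | CC(=O)c1c(O)cc(O)cc1F | intermediate
3 | 1-(2-fluoro-6-hydroxy-4-methoxyphenyl)ethan-1-one | CC(=O)c1c(O)cc(OC)cc1F | intermediate
4 | 1-[2-(benzyloxy)-6-fluoro-4-methoxyphenyl]ethan-1-one | CC(=O)c1c(OCc2ccccc2)cc(OC)cc1F | intermediate
5 | {[1-(2-(benzyloxy)-6-fluoro-4-methoxyphenyl)ethenyl]oxy}trimethylsilane | C=C(O[Si](C)(C)C)c1c(OCc2ccccc2)cc(OC)cc1F | intermediate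
6 | 1-[2,4-bis(benzyloxy)-6-fluorophenyl]ethan-1-one | CC(=O)c1c(OCc2ccccc2)cc(OCc2ccccc2)cc1F | intermediate
7 | {[1-(2,4-bis(benzyloxy)-6-fluorophenyl)ethenyl]oxy}trimethylsilane | C=C(O[Si](C)(C)C)c1c(OCc2ccccc2)cc(OCc2ccccc2)cc1F | intermediate
8 | 4-(benzyloxy)-3-hydroxybenzaldehyde | O=Cc1ccc(OCc2ccccc2)c(O)c1 | starting material
9 | 2-(4-bromophenyl)-1,3-dioxolane | Brc1ccc(cc1)C1OCCO1 | starting material
10 | 4-(benzyloxy)-3-[4-(1,3-dioxolan-2-yl)phenoxy]benzaldehyde | O=Cc1ccc(OCc2ccccc2)c(Oc2ccc(cc2)C2OCCO2)c1 | intermediate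
11 | (3S)-1-[2-(benzyloxy)-6-fluoro-4-methoxyphenyl]-3-{4-(benzyloxy)-3-[4-(1,3-dioxolan-2-yl)phenoxy]phenyl}-3-[(trimethylsilyl)oxy]propan-1-one | COc1cc(F)c(C(=O)C[C@H](O[Si](C)(C)C)c2ccc(OCc3ccccc3)c(Oc3ccc(cc3)C3OCCO3)c2)c(OCc2ccccc2)c1 | intermediate
12 | (2S)-5-(benzyloxy)-2-{4-(benzyloxy)-3-[4-(1,3-dioxolan-2-yl)phenoxy]phenyl}-7-methoxychroman-4-one | COc1cc(OCc2ccccc2)c2c(c1)O[C@H](c1ccc(OCc3ccccc3)c(Oc3ccc(cc3)C3OCCO3)c1)CC2=O | intermediate
13 | 4-{2-(benzyloxy)-5-[(2S)-5-(benzyloxy)-7-methoxy-4-oxochroman-2-yl]phenoxy}benzaldehyde | COc1cc(OCc2ccccc2)c2c(c1)O[C@H](c1ccc(OCc3ccccc3)c(Oc3ccc(C=O)cc3)c1)CC2=O | intermediate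
14 | (3S)-1-[2,4-bis(benzyloxy)-6-fluorophenyl]-3-(4-{2-(benzyloxy)-5-[(2S)-5-(benzyloxy)-7-methoxy-4-oxochroman-2-yl]phenoxy}phenyl)-3-[(trimethylsilyl)oxy]propan-1-one | COc1cc(OCc2ccccc2)c2c(c1)O[C@H](c1ccc(OCc3ccccc3)c(Oc3ccc(cc3)[C@@H](O[Si](C)(C)C)CC(=O)c3c(F)cc(OCc4ccccc4)cc3OCc3ccccc3)c1)CC2=O | intermediate
15 | (2S)-5,7-bis(benzyloxy)-2-(4-{2-(benzyloxy)-5-[(2S)-5-(benzyloxy)-7-methoxy-4-oxochroman-2-yl]phenoxy}phenyl)chroman-4-one | COc1cc(OCc2ccccc2)c2c(c1)O[C@H](c1ccc(OCc3ccccc3)c(Oc3ccc([C@@H]4CC(=O)c5c(OCc6ccccc6)cc(OCc6ccccc6)cc5O4)cc3)c1)CC2=O | intermediate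
16 | 7-O-methyltetrahydroochnaflavone, (2S)-2-(4-{2-hydroxy-5-[(2S)-5-hydroxy-7-methoxy-4-oxochroman-2-yl]phenoxy}phenyl)-5,7-dihydroxychroman-4-one | COc1cc(O)c2c(c1)O[C@H](c1ccc(O)c(Oc3ccc([C@@H]4CC(=O)c5c(O)cc(O)cc5O4)cc3)c1)CC2=O | target

**Step count**

Total steps: 11. Longest linear sequence: 8 (steps 1, 2, 3, 4, 8, 9, 10, 11).

**Steps most likely to fail**

Step 8. Retro-aldol cleavage or E1cB dehydration of the aldolate may outrun the ring closure during the fluoride stage and erode the enantiomeric purity, and the Lewis acid may ionise the dioxolane. The fallback closes the ring from the phenol side under neutral conditions; it sets out from 10 and returns at 12. Commercial 1-(2,6-dihydroxy-4-methoxyphenyl)ethan-1-one is monobenzylated (BnBr 1 equiv, K2CO3, acetone) to 1-[2-(benzyloxy)-6-hydroxy-4-methoxyphenyl]ethan-1-one F1. Double silylation (LiN(SiMe3)2 2.2 equiv, TMSCl) should give the aryl silyl ether enol silane F2. Its Mukaiyama aldol with 10 under the enantiomeric catalyst (from N-tosyl-(S)-tryptophan, re-face attack) should give the bis-silylated (3R)-aldol F3, which is desilylated in the work-up with Bu4NF/AcOH to the (3R)-hydroxy phenol F4. Mitsunobu ring closure (PPh3, DIAD, THF, 0 °C) with inversion at the carbinol then forms the O1–C2 bond and gives 12.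

Step 10. Base-mediated ring opening (retro-oxa-Michael) of the flavanone already present may scramble its C2, and its carbonyl may sequester the boron catalyst. The fallback uses the same neutral Mitsunobu closure; it sets out from 13 and returns at 15. Commercial 1-(2,4,6-trihydroxyphenyl)ethan-1-one is dibenzylated (BnBr 2 equiv, K2CO3, DMF) to 1-[2,4-bis(benzyloxy)-6-hydroxyphenyl]ethan-1-one F5 and doubly silylated to the aryl silyl ether enol silane F6. Mukaiyama aldol with 13 under the (S)-tryptophan-derived catalyst (stoichiometric if the flavanone carbonyl slows turnover) should give the bis-silylated (3R)-aldol F7 and, after Bu4NF/AcOH, the (3R)-hydroxy phenol F8. Mitsunobu closure (PPh3, DIAD, THF, 0 °C) with inversion gives 15.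

Step 7. The ortho-alkoxy, formyl-deactivated phenoxide may couple too slowly with the unactivated aryl bromide, so that protodebromination and catalyst decay take over. The fallback replaces copper catalysis by SNAr on an activated fluoroarene; it sets out from 8 and returns at 10. Reduction of 8 (NaBH4, MeOH, 0 °C) gives 2-(benzyloxy)-5-(hydroxymethyl)phenol F9. SNAr of its phenoxide with 4-fluorobenzaldehyde (K2CO3, DMF, 90 °C) gives 4-[2-(benzyloxy)-5-(hydroxymethyl)phenoxy]benzaldehyde F10. Acetalisation (ethylene glycol, PPTS, benzene, reflux with water removal) gives {4-(benzyloxy)-3-[4-(1,3-dioxolan-2-yl)phenoxy]phenyl}methanol F11, and benzylic oxidation (MnO2, CH2Cl2, 23 °C) gives 10.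

**Further compounds**

F1 | step 8 | 1-[2-(benzyloxy)-6-hydroxy-4-methoxyphenyl]ethan-1-one | CC(=O)c1c(O)cc(OC)cc1OCc1ccccc1
F2 | step 8 | {[1-(2-(benzyloxy)-4-methoxy-6-[(trimethylsilyl)oxy]phenyl)ethenyl]oxy}trimethylsilane | C=C(O[Si](C)(C)C)c1c(O[Si](C)(C)C)cc(OC)cc1OCc1ccccc1
F3 | step 8 | (3R)-1-{2-(benzyloxy)-4-methoxy-6-[(trimethylsilyl)oxy]phenyl}-3-{4-(benzyloxy)-3-[4-(1,3-dioxolan-2-yl)phenoxy]phenyl}-3-[(trimethylsilyl)oxy]propan-1-one | COc1cc(O[Si](C)(C)C)c(C(=O)C[C@@H](O[Si](C)(C)C)c2ccc(OCc3ccccc3)c(Oc3ccc(cc3)C3OCCO3)c2)c(OCc2ccccc2)c1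
F4 | step 8 | (3R)-1-[2-(benzyloxy)-6-hydroxy-4-methoxyphenyl]-3-{4-(benzyloxy)-3-[4-(1,3-dioxolan-2-yl)phenoxy]phenyl}-3-hydroxypropan-1-one | COc1cc(O)c(C(=O)C[C@@H](O)c2ccc(OCc3ccccc3)c(Oc3ccc(cc3)C3OCCO3)c2)c(OCc2ccccc2)c1
F5 | step 10 | 1-[2,4-bis(benzyloxy)-6-hydroxyphenyl]ethan-1-one | CC(=O)c1c(O)cc(OCc2ccccc2)cc1OCc1ccccc1
F6 | step 10 | {[1-(2,4-bis(benzyloxy)-6-[(trimethylsilyl)oxy]phenyl)ethenyl]oxy}trimethylsilane | C=C(O[Si](C)(C)C)c1c(O[Si](C)(C)C)cc(OCc2ccccc2)cc1OCc1ccccc1
F7 | step 10 | (3R)-1-{2,4-bis(benzyloxy)-6-[(trimethylsilyl)oxy]phenyl}-3-(4-{2-(benzyloxy)-5-[(2S)-5-(benzyloxy)-7-methoxy-4-oxochroman-2-yl]phenoxy}phenyl)-3-[(trimethylsilyl)oxy]propan-1-one | COc1cc(OCc2ccccc2)c2c(c1)O[C@H](c1ccc(OCc3ccccc3)c(Oc3ccc(cc3)[C@H](O[Si](C)(C)C)CC(=O)c3c(O[Si](C)(C)C)cc(OCc4ccccc4)cc3OCc3ccccc3)c1)CC2=O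
F8 | step 10 | (3R)-1-[2,4-bis(benzyloxy)-6-hydroxyphenyl]-3-(4-{2-(benzyloxy)-5-[(2S)-5-(benzyloxy)-7-methoxy-4-oxochroman-2-yl]phenoxy}phenyl)-3-hydroxypropan-1-one | COc1cc(OCc2ccccc2)c2c(c1)O[C@H](c1ccc(OCc3ccccc3)c(Oc3ccc(cc3)[C@H](O)CC(=O)c3c(O)cc(OCc4ccccc4)cc3OCc3ccccc3)c1)CC2=O
F9 | step 7 | 2-(benzyloxy)-5-(hydroxymethyl)phenol | OCc1ccc(OCc2ccccc2)c(O)c1
F10 | step 7 | 4-[2-(benzyloxy)-5-(hydroxymethyl)phenoxy]benzaldehyde | O=Cc1ccc(Oc2cc(CO)ccc2OCc2ccccc2)cc1
F11 | step 7 | {4-(benzyloxy)-3-[4-(1,3-dioxolan-2-yl)phenoxy]phenyl}methanol | OCc1ccc(OCc2ccccc2)c(Oc2ccc(cc2)C2OCCO2)c1
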